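**Plan**
- Retrosynthesis: the pyran ring is cut at C3=C4. This cis-alkene lies between aryl carbon C4a and the fully substituted C2, so it opens to two vinyl groups held ortho by the C8a–O–C2 ether (ring-closing metathesis). Next cut is the O–C2 bond (Pd-catalysed asymmetric allylic etherification), then the side-chain alkene (methylalumination of a terminal alkyne).
- The cyclohexane is built inside a temporary bicyclic enone (Michael addition, aldol), whose ring fixes the two methyl groups trans. Eschenmoser–Tanabe fragmentation opens it to the ring ketone (later the exocyclic methylidene) and an alkyne whose two carbons become C2 and C3 of the chromene.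
- The arene comes from 2,4,5-trihydroxybenzaldehyde by silylation, methylation, Dakin oxidation, ortho-formylation and Wittig methylenation.
- Forward order: cyclohexane (bicyclic, then opened), side chain, aryl ether, pyran ring (last ring), desilylation.
- Stereochemistry: the quaternary ring carbon from the (S)-1-phenylethylamine imine, the ring CH(CH3) by equilibration in the bicyclic enone, C2 from the chiral Pd ligand.

Key step: step 14

Assumption: the (S)-1-phenylethylamine imine of 2,6-dimethylcyclohexanone is taken to alkylate with the facial sense known for 2-methylcyclohexanone (R quaternary carbon); if the sense proves opposite, the antipodal amine is used with no other change.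

**Route**

Step 1
Reactants: 1 2,6-dimethylcyclohexanone (cis/trans mixture); 2 (S)-1-phenylethylamine; 3 methyl vinyl ketone
Product: 6 (2R)-2,6-dimethyl-2-(3-oxobutyl)cyclohexan-1-one (both C6 epimers), via ketimine 4 (not isolated), via alkylated ketimine 5 (not isolated)
Conditions: p-TsOH (cat.), toluene, reflux (Dean–Stark); then THF, rt; then aq. AcOH, rt
Reagents that add atoms: water O
Why: d'Angelo Michael addition, in which the secondary enamine tautomer of the chiral ketimine adds to the enone at its more substituted carbon on the face away from the phenyl group, so the quaternary carbon should form as R, while C6 is left open and hydrolysis returns the auxiliary.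

Step 2
Reactants: 6 (2R)-2,6-dimethyl-2-(3-oxobutyl)cyclohexan-1-one
Product: 7 (4aR,8R)-4a,8-dimethyl-4,4a,5,6,7,8-hexahydronaphthalen-2(3H)-one
Conditions: NaOMe, MeOH, rt to 60 °C
Reagents that add atoms: none
Why: Intramolecular aldol condensation (second stage of a Robinson annulation) in which C8 can epimerise through the extended dienolate and should settle equatorial, trans to the axial angular methyl group, because the cis isomer would suffer a 1,3-diaxial methyl–methyl contact.

Step 3
Reactants: 7 (4aR,8R)-4a,8-dimethyl-4,4a,5,6,7,8-hexahydronaphthalen-2(3H)-one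
Product: 8 (4aR,8R)-1,8a-epoxy-4a,8-dimethyloctahydronaphthalen-2(1H)-one (either epoxide face)
Conditions: 30% H2O2, aq. NaOH, MeOH, 0 °C to rt
Reagents that add atoms: hydrogen peroxide OO
Why: Weitz–Scheffer nucleophilic epoxidation of the enone, for which the face of attack does not matter because both oxirane carbons lose their configuration in step 4.

Step 4
Reactants: 8 (4aR,8R)-1,8a-epoxy-4a,8-dimethyloctahydronaphthalen-2(1H)-one
Product: 10 (2R,6R)-2-(but-3-yn-1-yl)-2,6-dimethylcyclohexan-1-one, via epoxy tosylhydrazone 9 (not isolated)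
Conditions: TsNHNH2, AcOH/CH2Cl2 (1:1), −20 °C to rt
Reagents that add atoms: none
Why: Eschenmoser–Tanabe fragmentation, in which the tosylhydrazone opens the oxirane and then cleaves the C1–C8a bond with loss of dinitrogen and sulfinate to give the ring ketone and the terminal alkyne, the cold weakly acidic medium being chosen so that the methyl-bearing α-carbon does not enolise.

Step 5
Reactants: 10 (2R,6R)-2-(but-3-yn-1-yl)-2,6-dimethylcyclohexan-1-one
Product: 11 (1R,3R)-1-(but-3-yn-1-yl)-1,3-dimethyl-2-methylidenecyclohexane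
Conditions: Zn, CH2Br2, TiCl4, THF/CH2Cl2, 0 °C to rt
Reagents that add atoms: dibromomethane BrCBr
Why: Takai–Lombardo methylenation, whose non-basic zinc/titanium methylene reagent is the standard choice for hindered, enolisable ketones and should leave both the α-stereocentre and the alkyne untouched.

Step 6
Reactants: 11 (1R,3R)-1-(but-3-yn-1-yl)-1,3-dimethyl-2-methylidenecyclohexane
Product: 14 (2E)-5-[(1R,3R)-1,3-dimethyl-2-methylidenecyclohexyl]-3-methylpent-2-en-1-ol, via alkenylalane 12 (not isolated), via lithium alkenylalanate 13 (not isolated)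
Conditions: Me3Al, Cp2ZrCl2 (cat.), CH2Cl2, rt; n-BuLi, THF, −78 °C; (CH2O)n, rt; aq. HCl work-up
Reagents that add atoms: trimethylaluminium C[Al](C)C; paraformaldehyde (as formaldehyde) C=O
Why: Negishi zirconium-catalysed carboalumination adds methyl and aluminium syn across the terminal alkyne (methyl to the internal carbon), and the derived alanate is hydroxymethylated with retention to give the E allylic alcohol, while the hindered 1,1-disubstituted ring alkene does not carbometalate.

Step 7
Reactants: 14 (2E)-5-[(1R,3R)-1,3-dimethyl-2-methylidenecyclohexyl]-3-methylpent-2-en-1-ol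
Product: 15 (2E)-5-[(1R,3R)-1,3-dimethyl-2-methylidenecyclohexyl]-3-methylpent-2-en-1-yl methyl carbonate
Conditions: ClCO2Me, pyridine, CH2Cl2, 0 °C
Reagents that add atoms: methyl chloroformate COC(=O)Cl
Why: Plain O-acylation of a primary allylic alcohol to the carbonate leaving group needed in step 13.

Step 8
Reactants: 16 2,4,5-trihydroxybenzaldehyde
Product: 17 4,5-bis[(tert-butyldimethylsilyl)oxy]-2-hydroxybenzaldehyde
Conditions: TBSCl (2.1 equiv), imidazole, CH2Cl2/DMF, 0 °C
Reagents that add atoms: tert-butyldimethylsilyl chloride CC(C)(C)[Si](C)(C)Cl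
Why: Selective silylation, since the 2-hydroxyl is hydrogen-bonded to the aldehyde and is the least reactive of the three.

Step 9
Reactants: 17 4,5-bis[(tert-butyldimethylsilyl)oxy]-2-hydroxybenzaldehyde
Product: 18 4,5-bis[(tert-butyldimethylsilyl)oxy]-2-methoxybenzaldehyde
Conditions: MeOH, PPh3, DIAD, THF, 0 °C to rt
Reagents that add atoms: methanol CO
Why: Mitsunobu O-methylation of the acidic phenol under neutral conditions, chosen so that the base-labile aryl silyl ethers survive.

Step 10
Reactants: 18 4,5-bis[(tert-butyldimethylsilyl)oxy]-2-methoxybenzaldehyde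
Product: 20 4,5-bis[(tert-butyldimethylsilyl)oxy]-2-methoxyphenol, via aryl formate 19 (not isolated)
Conditions: mCPBA, NaHCO3, CH2Cl2, 0 °C to rt; then Et3N, MeOH, 0 °C
Reagents that add atoms: 3-chloroperoxybenzoic acid OOC(=O)c1cccc(Cl)c1
Why: Dakin-type Baeyer–Villiger oxidation, in which the electron-rich aryl group migrates in preference to hydrogen and the labile formate is removed by mild methanolysis.

Step 11
Reactants: 20 4,5-bis[(tert-butyldimethylsilyl)oxy]-2-methoxyphenol
Product: 21 5,6-bis[(tert-butyldimethylsilyl)oxy]-2-hydroxy-3-methoxybenzaldehyde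
Conditions: MgCl2, Et3N, (CH2O)n, THF, reflux
Reagents that add atoms: paraformaldehyde (as formaldehyde) C=O
Why: Casnati–Skattebøl ortho-formylation, in which the magnesium phenoxide delivers formaldehyde to the only free ortho position and a second formaldehyde oxidises the benzylic alkoxide to the aldehyde.

Step 12
Reactants: 21 5,6-bis[(tert-butyldimethylsilyl)oxy]-2-hydroxy-3-methoxybenzaldehyde
Product: 22 3,4-bis[(tert-butyldimethylsilyl)oxy]-2-ethenyl-6-methoxyphenol
Conditions: Ph3PCH3Br, NaN(SiMe3)2 (2.2 equiv of ylide), THF, 0 °C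
Reagents that add atoms: methyltriphenylphosphonium bromide C[P+](c1ccccc1)(c1ccccc1)c1ccccc1.[Br-]
Why: Wittig methylenation of a salicylaldehyde with excess salt-free ylide, the first equivalent serving only to deprotonate the phenol.

Step 13
Reactants: 15 (2E)-5-[(1R,3R)-1,3-dimethyl-2-methylidenecyclohexyl]-3-methylpent-2-en-1-yl methyl carbonate; 22 3,4-bis[(tert-butyldimethylsilyl)oxy]-2-ethenyl-6-methoxyphenol
Product: 23 1-{[(3S)-5-[(1R,3R)-1,3-dimethyl-2-methylidenecyclohexyl]-3-methylpent-1-en-3-yl]oxy}-2-ethenyl-6-methoxy-3,4-bis[(tert-butyldimethylsilyl)oxy]benzene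
Conditions: Pd2(dba)3·CHCl3 (2.5 mol%), DACH-phenyl Trost ligand (7.5 mol%; a single enantiomer, whichever gives the S ether), n-Bu4NCl (cat.), CH2Cl2, rt
Reagents that add atoms: none
Why: Trost asymmetric allylic alkylation, in which zerovalent palladium ionises the carbonate, the phenol attacks the more substituted terminus of the π-allyl complex as is usual for phenols with this ligand class, and the chiral ligand sets the new tertiary ether carbon as S.

Step 14
Reactants: 23 1-{[(3S)-5-[(1R,3R)-1,3-dimethyl-2-methylidenecyclohexyl]-3-methylpent-1-en-3-yl]oxy}-2-ethenyl-6-methoxy-3,4-bis[(tert-butyldimethylsilyl)oxy]benzene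
Product: 24 (2S)-5,6-bis[(tert-butyldimethylsilyl)oxy]-2-{2-[(1R,3R)-1,3-dimethyl-2-methylidenecyclohexyl]ethyl}-8-methoxy-2-methyl-2H-chromene
Conditions: second-generation Grubbs catalyst (H2IMes)(PCy3)Cl2Ru=CHPh (5 mol%), toluene (0.01 M), 70 °C, argon sparge
Reagents that add atoms: none
Why: Ring-closing olefin metathesis: the ruthenium alkylidene loads onto the styrenyl vinyl group on C4a, the resulting arylidene undergoes intramolecular [2+2] cycloaddition with the vinyl group on C2, and the ruthenacyclobutane collapses to the C3=C4 alkene with loss of ethene. The closest known reaction type is the ring-closing metathesis of 2-vinylaryl 1,1-disubstituted allyl ethers to 2,2-disubstituted 2H-chromenes. The six-membered pyran ring is closed between two terminal alkene carbons held in a 1,6 relation by the C8a–O–C2 ether, and the ring enforces the cis alkene. No stereocentre is formed; C2 is fully substituted and none of its bonds is broken, so the S configuration from step 13 is carried through. The step needs chemoselectivity among three alkenes, and the exocyclic methylidene, flanked by a quaternary and a tertiary carbon, is too hindered to enter a ruthenacyclobutane. Dilution and the fully substituted C2 (Thorpe–Ingold effect) should favour ring closure over intermolecular metathesis.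

Step 15
Reactants: 24 (2S)-5,6-bis[(tert-butyldimethylsilyl)oxy]-2-{2-[(1R,3R)-1,3-dimethyl-2-methylidenecyclohexyl]ethyl}-8-methoxy-2-methyl-2H-chromene
Product: 25 (2S)-2-{2-[(1R,3R)-1,3-dimethyl-2-methylidenecyclohexyl]ethyl}-8-methoxy-2-methyl-2H-chromene-5,6-diol
Conditions: n-Bu4NF, AcOH, degassed THF, 0 °C, argon
Reagents that add atoms: none
Why: Fluoride cleavage of aryl silyl ethers, buffered with acetic acid so that the air-sensitive catechol is never present as its dianion and neither the chromene nor the exocyclic alkene meets acid or base strong enough to affect it.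

**Compound list**
1 | 2,6-dimethylcyclohexanone (cis/trans mixture) | CC1CCCC(C)C1=O | starting material
2 | (S)-1-phenylethylamine | C[C@H](N)c1ccccc1 | starting material
3 | methyl vinyl ketone | CC(=O)C=C | starting material
4 | (1S)-N-(2,6-dimethylcyclohexylidene)-1-phenylethanamine | C[C@H](N=C1C(C)CCCC1C)c1ccccc1 | intermediate
5 | 4-[(1R)-1,3-dimethyl-2-{[(1S)-1-phenylethyl]imino}cyclohexyl]butan-2-one | C[C@H](N=C1C(C)CCC[C@]1(C)CCC(C)=O)c1ccccc1 | intermediate
6 | (2R)-2,6-dimethyl-2-(3-oxobutyl)cyclohexan-1-one (both C6 epimers) | O=C1C(C)CCC[C@]1(C)CCC(C)=O | intermediate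
7 | (4aR,8R)-4a,8-dimethyl-4,4a,5,6,7,8-hexahydronaphthalen-2(3H)-one | O=C1C=C2[C@H](C)CCC[C@]2(C)CC1 | intermediate
8 | (4aR,8R)-1,8a-epoxy-4a,8-dimethyloctahydronaphthalen-2(1H)-one (either epoxide face) | O=C1C2OC23[C@H](C)CCC[C@]3(C)CC1 | intermediate
9 | 4-methylbenzenesulfonohydrazone of 8 | Cc1ccc(cc1)S(=O)(=O)NN=C1C2OC23[C@H](C)CCC[C@]3(C)CC1 | intermediate
10 | (2R,6R)-2-(but-3-yn-1-yl)-2,6-dimethylcyclohexan-1-one | O=C1[C@H](C)CCC[C@]1(C)CCC#C | intermediate
11 | (1R,3R)-1-(but-3-yn-1-yl)-1,3-dimethyl-2-methylidenecyclohexane | C=C1[C@H](C)CCC[C@]1(C)CCC#C | intermediate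
12 | [(1E)-4-[(1R,3R)-1,3-dimethyl-2-methylidenecyclohexyl]-2-methylbut-1-en-1-yl]dimethylalumane | C=C1[C@H](C)CCC[C@]1(C)CC/C(C)=C/[Al](C)C | intermediate
13 | lithium butyl[(1E)-4-[(1R,3R)-1,3-dimethyl-2-methylidenecyclohexyl]-2-methylbut-1-en-1-yl]dimethylaluminate | [Li+].C=C1[C@H](C)CCC[C@]1(C)CC/C(C)=C/[Al-](C)(C)CCCC | intermediate
14 | (2E)-5-[(1R,3R)-1,3-dimethyl-2-methylidenecyclohexyl]-3-methylpent-2-en-1-ol | C=C1[C@H](C)CCC[C@]1(C)CC/C(C)=C/CO | intermediate
15 | (2E)-5-[(1R,3R)-1,3-dimethyl-2-methylidenecyclohexyl]-3-methylpent-2-en-1-yl methyl carbonate | C=C1[C@H](C)CCC[C@]1(C)CC/C(C)=C/COC(=O)OC | intermediate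
16 | 2,4,5-trihydroxybenzaldehyde | O=Cc1cc(O)c(O)cc1O | starting material
17 | 4,5-bis[(tert-butyldimethylsilyl)oxy]-2-hydroxybenzaldehyde | O=Cc1cc(O[Si](C)(C)C(C)(C)C)c(O[Si](C)(C)C(C)(C)C)cc1O | intermediate
18 | 4,5-bis[(tert-butyldimethylsilyl)oxy]-2-methoxybenzaldehyde | O=Cc1cc(O[Si](C)(C)C(C)(C)C)c(O[Si](C)(C)C(C)(C)C)cc1OC | intermediate
19 | 4,5-bis[(tert-butyldimethylsilyl)oxy]-2-methoxyphenyl formate | O=COc1cc(O[Si](C)(C)C(C)(C)C)c(O[Si](C)(C)C(C)(C)C)cc1OC | intermediate
20 | 4,5-bis[(tert-butyldimethylsilyl)oxy]-2-methoxyphenol | Oc1cc(O[Si](C)(C)C(C)(C)C)c(O[Si](C)(C)C(C)(C)C)cc1OC | intermediate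
21 | 5,6-bis[(tert-butyldimethylsilyl)oxy]-2-hydroxy-3-methoxybenzaldehyde | O=Cc1c(O)c(OC)cc(O[Si](C)(C)C(C)(C)C)c1O[Si](C)(C)C(C)(C)C | intermediate
22 | 3,4-bis[(tert-butyldimethylsilyl)oxy]-2-ethenyl-6-methoxyphenol | C=Cc1c(O)c(OC)cc(O[Si](C)(C)C(C)(C)C)c1O[Si](C)(C)C(C)(C)C | intermediate
23 | 1-{[(3S)-5-[(1R,3R)-1,3-dimethyl-2-methylidenecyclohexyl]-3-methylpent-1-en-3-yl]oxy}-2-ethenyl-6-methoxy-3,4-bis[(tert-butyldimethylsilyl)oxy]benzene | C=C1[C@H](C)CCC[C@]1(C)CC[C@@](Oc1c(OC)cc(O[Si](C)(C)C(C)(C)C)c(O[Si](C)(C)C(C)(C)C)c1C=C)(C)C=C | intermediate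
24 | (2S)-5,6-bis[(tert-butyldimethylsilyl)oxy]-2-{2-[(1R,3R)-1,3-dimethyl-2-methylidenecyclohexyl]ethyl}-8-methoxy-2-methyl-2H-chromene | C=C1[C@H](C)CCC[C@]1(C)CC[C@@]1(C)C=Cc2c(O[Si](C)(C)C(C)(C)C)c(O[Si](C)(C)C(C)(C)C)cc(OC)c2O1 | intermediate
25 | (2S)-2-{2-[(1R,3R)-1,3-dimethyl-2-methylidenecyclohexyl]ethyl}-8-methoxy-2-methyl-2H-chromene-5,6-diol | C=C1[C@H](C)CCC[C@]1(C)CC[C@@]1(C)C=Cc2c(O)c(O)cc(OC)c2O1 | target

**Totals**
Total step count: 15.
Longest linear sequence: 10 steps (steps 1 to 7, then 13 to 15, from 2,6-dimethylcyclohexanone).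

**Steps most likely to fail**

Step 13. The hindered, 2,6-disubstituted phenoxide may attack the unsubstituted allyl terminus instead, and re-ionisation of the tertiary aryl ether by the catalyst may erode both regio- and enantiopurity. The fallback sets out from 14 (with 22) and comes back at 23. Sharpless asymmetric epoxidation of 14 (Ti(OiPr)4, D-(−)-diethyl tartrate, t-BuOOH, 4 Å molecular sieves, CH2Cl2, −20 °C) would give the (2R,3R)-epoxy alcohol F1. Opening of F1 by phenol 22, mediated by Ti(OiPr)4, at the fully substituted C3 with inversion would give the (2R,3S)-3-aryloxy-1,2-diol F2. Cleavage with NaIO4 (THF/H2O) would give the (2S)-2-aryloxy aldehyde F3, which has no α-hydrogen and cannot epimerise. Wittig methylenation (Ph3PCH3Br, NaN(SiMe3)2, THF) would then give 23. The epoxide opening at a tertiary carbon by a hindered phenol is itself demanding and may need forcing.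

Step 5. Addition to the doubly α-branched ketone may be slow, and competing enolisation would scramble the methyl-bearing stereocentre. The fallback sets out from 10 and comes back at 11. Addition of Me3SiCH2Li activated with CeCl3 (THF, −78 °C; excess, since the alkyne proton consumes one equivalent) would give the β-hydroxysilane F4. Peterson elimination with KH in THF would then give 11.

Step 3. Conjugate addition of hydroperoxide to the fully substituted β-carbon, flanked by a quaternary and a tertiary carbon, may be too slow. The fallback sets out from 7 and comes back at 8. Luche reduction (NaBH4, CeCl3·7H2O, MeOH) would give the allylic alcohol F5. Hydroxyl-directed epoxidation (VO(acac)2, t-BuOOH, CH2Cl2) would give the epoxy alcohol F6. Oxidation with Dess–Martin periodinane would then give 8.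

Further compounds
F1 | step 13 | [(2R,3R)-3-{2-[(1R,3R)-1,3-dimethyl-2-methylidenecyclohexyl]ethyl}-3-methyloxiran-2-yl]methanol | C=C1[C@H](C)CCC[C@]1(C)CC[C@@]1(C)O[C@@H]1CO
F2 | step 13 | (2R,3S)-3-{3,4-bis[(tert-butyldimethylsilyl)oxy]-2-ethenyl-6-methoxyphenoxy}-5-[(1R,3R)-1,3-dimethyl-2-methylidenecyclohexyl]-3-methylpentane-1,2-diol | C=C1[C@H](C)CCC[C@]1(C)CC[C@@](Oc1c(OC)cc(O[Si](C)(C)C(C)(C)C)c(O[Si](C)(C)C(C)(C)C)c1C=C)(C)[C@H](O)CO
F3 | step 13 | (2S)-2-{3,4-bis[(tert-butyldimethylsilyl)oxy]-2-ethenyl-6-methoxyphenoxy}-4-[(1R,3R)-1,3-dimethyl-2-methylidenecyclohexyl]-2-methylbutanal | C=C1[C@H](C)CCC[C@]1(C)CC[C@@](Oc1c(OC)cc(O[Si](C)(C)C(C)(C)C)c(O[Si](C)(C)C(C)(C)C)c1C=C)(C)C=O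
F4 | step 5 | (2R,6R)-2-(but-3-yn-1-yl)-2,6-dimethyl-1-[(trimethylsilyl)methyl]cyclohexan-1-ol (carbinol epimers) | C[Si](C)(C)CC1(O)[C@H](C)CCC[C@]1(C)CCC#C
F5 | step 3 | (4aR,8R)-4a,8-dimethyl-2,3,4,4a,5,6,7,8-octahydronaphthalen-2-ol | OC1C=C2[C@H](C)CCC[C@]2(C)CC1
F6 | step 3 | (4aR,8R)-1,8a-epoxy-4a,8-dimethyldecahydronaphthalen-2-ol | OC1C2OC23[C@H](C)CCC[C@]3(C)CC1
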